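## Analysis of the target

Compound 26 is a (2R)-flavan: a chroman whose benzo ring (ring A, C4a to C8a) is fused to a dihydropyran (O1, C2, C3, C4), with a 3-hydroxy-5-methoxyphenyl group (ring B) on C2. C2 is the only stereocentre. It is a benzylic ether carbon with nothing to be related to, so it must be set by a catalyst and then kept away from any step that ionises or cleaves the C2–O1 bond. Ring A is pentasubstituted: OMe on C5, H on C6, OH on C7, prenyl on C8, O1 on C8a and the C4 methylene on C4a. The sensitive groups are the prenyl alkene (acid closes it onto the C7 hydroxyl, hydrogenation saturates it), two free phenols on electron-rich rings, and the benzylic C2–O1 bond, which excludes hydrogenolysis. The difficulty lies in ring A: three oxygens of a phloroglucinol core must end up as three different functions, and the prenyl group must sit on C8 and not on C6, which electrophilic substitution does not decide cleanly. The strategy rests on the pattern of ring A itself. Its oxygens are on C5, C7 and C8a and the prenyl-bearing C8 lies between C7 and C8a. That is the pattern formed when a vinylketene from a 3-methoxycyclobutenone (C4a, C5, C6, C7) combines with an alkynyl ether (C8, C8a). The alkynyl ether oxygen is O1 and is bound to C2, so the C2–C3–C4 chain can tether the two partners and the pyran ring closes in the same event.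

## Retrosynthetic reasoning

26 is traced back to its ring B methoxymethyl ether 25. An acetal is used for this phenol because it must survive strong base, organolithium and organozinc species and fluoride. Its removal under mild acid is the only operation after the key step.

In 25, ring A is cut at C7–C8, C4a–C8a and C6–C7. This leads to cyclobutenone 20, in which C4a, C5, C6 and C7 are the four ring carbons and C8 and C8a are the carbons of an alkynyl ether held on the C2 oxygen. The cut is made here because every ring A substituent is then fixed by chain connectivity: methoxy on the ring carbon that becomes C5, prenyl on the alkyne terminus that becomes C8, and the carbonyl that becomes the C7 phenol. Both rings are gained at once and no aromatic substitution is needed. The forward reaction must open the four-membered ring to vinylketene 21, add it across the tethered alkyne to 22, reopen to dienylketene 23, close ring A to 24 and tautomerise. The alkynyl ether in 20 is secondary and benzylic and is lost on heating (retro-ene elimination, sigmatropic shift onto ring B). The opening of 20 is therefore driven by light near ambient temperature. Heat is applied only after the alkynyl ether has been consumed in 22.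

20 is cut at C4–C4a into primary iodide 15 and iodocyclobutenone 18. The linear alternative would build the four-membered ring on the chain by a ketene cycloaddition and then convert the C2 hydroxyl into the alkynyl ether. It fails twice. Alkynyl ethers are made with organolithium reagents, which add to a cyclobutenone carbonyl. A ketene generated on a chain that already carries the alkynyl ether would be trapped by it. The alkynyl ether is therefore completed first and the ring is brought in intact. The union through organozinc 19 under palladium catalysis is neutral and runs at room temperature.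

18 comes from 17 by iodination at the nucleophilic α-carbon of the vinylogous ester. 17 comes from dione 16 by O-methylation. The two carbonyls of 16 are equivalent, so only one enol ether can form.

15 is derived from alcohol 13 and this from silyl ether 12 by functional group changes at the chain end. 12 is cut at the bond between C8 and the prenyl group into lithium alkynyl ether 11 and bromide 10. 11 goes back to dichlorovinyl ether 9, and 9 to alcohol 7 and the two-carbon unit 8. In this sequence the oxygen of 7 attacks carbon. The C2–O bond is never broken, so the configuration of 7 is carried into 20.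

7 is the mono-silyl ether of diol 6, which comes from hydroxy ester 5 by reduction. 5 is the product of an asymmetric transfer hydrogenation of keto ester 4, which sets C2. 4 is cut at C2–C3 into benzoate 2 and ester 3 (Claisen condensation), and 2 is the acetal of phenol 1.

## Alternatives that were turned down

Alternative 1: The pyran ring is cut at C2–C3 and O1–C8a, and ring A is added afterwards. In the forward sense Ti(OiPr)4 with BINOL catalyses the hetero-Diels–Alder reaction of aldehyde A1 with siloxydiene A2, and acid work-up gives dihydropyranone A3.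
- For it: the reaction class is catalytic and well established for aromatic aldehydes, C2 is set in the key step, and A3 is reached in very few steps.
- Against it: A3 contains only O1, C2, C3, C4, C4a and C8a. The four carbons C5 to C8 with methoxy, hydroxyl and prenyl must still be annulated across the push–pull C4a=C8a bond, the new ring aromatised, and the C4 carbonyl, which the target lacks, removed. The ring A pattern is not fixed by the key step. The C2–O1 bond of A3 is β to the ketone, so base used in the annulation can open it by retro-oxa-Michael reaction and erode the stereocentre.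
- Comparison: on precedent and on setting the stereocentre inside the key step this route is the stronger one. The chosen route offers instead one step that delivers ring A fully substituted and the pyran ring at the right oxidation level, with one deprotection left.

Alternative 2: The cuts are C4–C4a and C8a–O1, with ring A taken as a ready-made arene. Pd(OAc)2 and norbornene (Catellani-type) join aryl iodide A4 and oxetane A5. Oxidative addition and norbornene insertion are followed by palladation of C4a–H, alkylation by ring opening of A5 at its CH2 carbon, norbornene extrusion and C–O reductive elimination to A6.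
- For it: it is the most convergent plan, the stereocentre arrives in A5 and is not touched, and A6 is one desilylation from 26. In step count it is probably shorter than the chosen route.
- Against it: A4 has iodine, prenyl and silyloxy on three adjacent carbons. Making it means solving by aromatic substitution the regiochemical problem that the benzannulation avoids. In the key step the prenyl alkene sits ortho to the arylpalladium centre and can insert. Oxetanes are weaker electrophiles than the epoxides and aziridines for which this ortho-alkylation and ipso-etherification is established. Six-membered C–O reductive elimination from the alkoxide competes with β-hydride elimination at the carbinol.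
- Comparison: it is stronger in convergence. The chosen route offers ring A regiochemistry that follows from connectivity and no palladium intermediate next to a prenyl group.

Alternative 3: The cuts are O1–C2 and C3–C4, with a formyl group on C3 that is removed later. A diarylprolinol silyl ether activates cinnamaldehyde A8 as an iminium ion. The C8a phenol of salicylaldehyde A7 adds to it, the enamine closes onto the C4a aldehyde, and dehydration gives chromene A9.
- For it: it is metal-free, the stereocentre is set catalytically in the ring-forming step, and the domino type is well known.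
- Against it: A7 is again a fully substituted ring A that needs regioselective prenylation and formylation of a phloroglucinol derivative. Its phenol is flanked by prenyl and its aldehyde by methoxy, and both are deactivated by the donor oxygens, which slows both stages. The oxa-Michael step is reversible and C2–H of A9 is allylic and benzylic, so enantiopurity can erode. A9 has C2 in the spatial arrangement of the target, and its descriptor is S only because the formyl-bearing C3 outranks ring B. After the key step the formyl group must be excised (for example with RhCl(PPh3)3 at high temperature) and the C3=C4 bond reduced without touching the prenyl alkene or the C2–O1 bond.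
- Comparison: its key step has the better precedent. The chosen route needs no chemoselective reduction and no sacrificial carbon.

Key step: step 13

Assumption: a secondary benzylic alkynyl ether of this kind is taken to be stable in solution up to about 25 °C, as primary benzylic and hindered secondary congeners are, so every operation on 12 to 20 is held at or below that temperature.

## Route

Step 1
Reactants: 1 methyl 3-hydroxy-5-methoxybenzoate
Product: 2 methyl 3-methoxy-5-(methoxymethoxy)benzoate
Conditions: MOMCl, iPr2NEt, CH2Cl2, 0 → 25 °C
Reagents that add atoms: chloromethyl methyl ether, COCCl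
Why: O-alkylation of the phenol to an acetal (Williamson type). The acetal is inert to the bases, organometallics and fluoride used later and is the only group left to remove after the key step.

Step 2
Reactants: 2 methyl 3-methoxy-5-(methoxymethoxy)benzoate; 3 ethyl acetate
Product: 4 ethyl 3-[3-methoxy-5-(methoxymethoxy)phenyl]-3-oxopropanoate
Conditions: LiN(SiMe3)2 (2.5 equiv), THF, −78 → 0 °C; aq. NH4Cl
Reagents that add atoms: none
Why: Crossed Claisen condensation. The lithium enolate of 3 acylates the non-enolisable benzoate, and deprotonation of the β-keto ester drives the equilibrium.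

Step 3
Reactants: 4 ethyl 3-[3-methoxy-5-(methoxymethoxy)phenyl]-3-oxopropanoate
Product: 5 ethyl (3R)-3-hydroxy-3-[3-methoxy-5-(methoxymethoxy)phenyl]propanoate
Conditions: RuCl(p-cymene)[(R,R)-TsDPEN] (cat.), HCO2H/Et3N (5:2), DMF, 40 °C
Reagents that add atoms: none
Why: Noyori asymmetric transfer hydrogenation of an aryl ketone. The (R,R)-diamine ligand places the aryl group against the η6-arene and delivers hydride to the face that gives the (R)-carbinol, which becomes C2 of the target.

Step 4
Reactants: 5 ethyl (3R)-3-hydroxy-3-[3-methoxy-5-(methoxymethoxy)phenyl]propanoate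
Product: 6 (1R)-1-[3-methoxy-5-(methoxymethoxy)phenyl]propane-1,3-diol
Conditions: LiAlH4, THF, 0 °C; aq. NaOH work-up
Reagents that add atoms: none
Why: Hydride reduction of the ester to the primary alcohol. The carbinol stereocentre is not involved.

Step 5
Reactants: 6 (1R)-1-[3-methoxy-5-(methoxymethoxy)phenyl]propane-1,3-diol
Product: 7 (1R)-1-[3-methoxy-5-(methoxymethoxy)phenyl]-3-[(triisopropylsilyl)oxy]propan-1-ol
Conditions: TIPSCl, imidazole, CH2Cl2, 0 °C
Reagents that add atoms: chlorotriisopropylsilane, CC(C)[Si](Cl)(C(C)C)C(C)C
Why: Selective silylation of the primary hydroxyl on steric grounds. The bulky triisopropylsilyl group is chosen because a smaller silyl group would migrate to the neighbouring alkoxide in step 6.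

Step 6
Reactants: 7 (1R)-1-[3-methoxy-5-(methoxymethoxy)phenyl]-3-[(triisopropylsilyl)oxy]propan-1-ol; 8 trichloroethylene
Product: 9 {(3R)-3-[(E)-1,2-dichloroethenyl]oxy-3-[3-methoxy-5-(methoxymethoxy)phenyl]propoxy}triisopropylsilane
Conditions: KH, THF, 0 → 25 °C; then 8, −50 → 25 °C
Reagents that add atoms: none
Why: The potassium alkoxide adds to dichloroacetylene formed in the flask from 8 by dehydrochlorination, and protonation gives the (E)-dichlorovinyl ether. The oxygen attacks carbon, so the C–O bond of the stereocentre stays intact.

Step 7
Reactants: 9 {(3R)-3-[(E)-1,2-dichloroethenyl]oxy-3-[3-methoxy-5-(methoxymethoxy)phenyl]propoxy}triisopropylsilane; 10 prenyl bromide (1-bromo-3-methylbut-2-ene)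
Product: 12 {(3R)-3-[3-methoxy-5-(methoxymethoxy)phenyl]-3-[(5-methylhex-4-en-1-yn-1-yl)oxy]propoxy}triisopropylsilane, via lithium alkynyl ether 11 (not isolated)
Conditions: n-BuLi (2.3 equiv), THF, −78 → −40 °C; then 10, DMPU, −78 → 0 °C
Reagents that add atoms: none
Why: Dehydrochlorination and chlorine–lithium exchange give lithium alkynyl ether 11, which is C-alkylated by SN2 attack at the primary carbon of the allylic bromide. This is the established route from dichlorovinyl ethers to substituted alkynyl ethers. The product is kept at or below 0 °C because it is thermally labile.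

Step 8
Reactants: 12 {(3R)-3-[3-methoxy-5-(methoxymethoxy)phenyl]-3-[(5-methylhex-4-en-1-yn-1-yl)oxy]propoxy}triisopropylsilane
Product: 13 (3R)-3-[3-methoxy-5-(methoxymethoxy)phenyl]-3-[(5-methylhex-4-en-1-yn-1-yl)oxy]propan-1-ol
Conditions: Bu4NF (hydrate), THF, 0 → 20 °C
Reagents that add atoms: none
Why: Fluoride cleaves the Si–O bond. The aryl acetal and the alkynyl ether tolerate basic fluoride, and the water of the reagent keeps the freed primary alkoxide protonated so that it does not add to the alkyne.

Step 9
Reactants: 13 (3R)-3-[3-methoxy-5-(methoxymethoxy)phenyl]-3-[(5-methylhex-4-en-1-yn-1-yl)oxy]propan-1-ol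
Product: 15 1-{(1R)-3-iodo-1-[(5-methylhex-4-en-1-yn-1-yl)oxy]propyl}-3-methoxy-5-(methoxymethoxy)benzene, via mesylate 14 (not isolated)
Conditions: MsCl, Et3N, CH2Cl2, −10 °C; then NaI, acetone, 20 °C
Reagents that add atoms: sodium iodide, [Na+].[I-]; methanesulfonyl chloride, CS(=O)(=O)Cl (its atoms stay in 14 only)
Why: Sulfonylation followed by Finkelstein substitution (SN2 at the primary carbon). The medium stays neutral to weakly basic and no electrophilic iodine meets the electron-rich alkyne.

Step 10
Reactants: 16 cyclobutane-1,3-dione
Product: 17 3-methoxycyclobut-2-en-1-one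
Conditions: Me3SiCHN2, MeOH/PhMe, 0 °C
Reagents that add atoms: (trimethylsilyl)diazomethane, C[Si](C)(C)C=[N+]=[N-]
Why: O-methylation of the strongly acidic enol of the dione by the diazoalkane. The two carbonyls are equivalent, so a single enol ether forms.

Step 11
Reactants: 17 3-methoxycyclobut-2-en-1-one
Product: 18 2-iodo-3-methoxycyclobut-2-en-1-one
Conditions: NIS, MeCN, 0 → 20 °C, dark
Reagents that add atoms: N-iodosuccinimide, O=C1CCC(=O)N1I
Why: Electrophilic α-iodination of a vinylogous ester at its nucleophilic C2 through an oxocarbenium ion and loss of a proton, as practised on 3-alkoxycycloalkenones.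

Step 12
Reactants: 15 1-{(1R)-3-iodo-1-[(5-methylhex-4-en-1-yn-1-yl)oxy]propyl}-3-methoxy-5-(methoxymethoxy)benzene; 18 2-iodo-3-methoxycyclobut-2-en-1-one
Product: 20 3-methoxy-2-{(3R)-3-[3-methoxy-5-(methoxymethoxy)phenyl]-3-[(5-methylhex-4-en-1-yn-1-yl)oxy]propyl}cyclobut-2-en-1-one, via alkylzinc iodide 19 (not isolated)
Conditions: Zn dust, LiCl, THF, 25 °C; then 18, Pd(OAc)2 (cat.), SPhos (cat.), THF, 20 °C
Reagents that add atoms: none
Why: Zinc inserts into the primary C–I bond without touching the alkynyl ether. Negishi coupling of 19 with the activated alkenyl iodide under zerovalent palladium then forms C4–C4a at room temperature. The ring is attached only now because it would not survive the organolithium chemistry of step 7, and a ketene route to it would not spare the alkynyl ether.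

Step 13
Reactants: 20 3-methoxy-2-{(3R)-3-[3-methoxy-5-(methoxymethoxy)phenyl]-3-[(5-methylhex-4-en-1-yn-1-yl)oxy]propyl}cyclobut-2-en-1-one
Product: 25 (2R)-5-methoxy-2-[3-methoxy-5-(methoxymethoxy)phenyl]-8-(3-methylbut-2-en-1-yl)-3,4-dihydro-2H-chromen-7-ol, via vinylketene 21 (not isolated), via fused vinylcyclobutenone 22 (not isolated), via dienylketene 23 (not isolated), via cyclohexadienone 24 (not isolated)
Conditions: hν (300 nm, Pyrex), degassed PhMe (0.005 M), 15–20 °C until 20 is consumed; then 80 °C, dark
Reagents that add atoms: none
Why: Proposed new method: irradiation of the vinylogous ester chromophore of 20 opens the four-membered ring (4π electrocyclic) to vinylketene 21, whose electrophilic carbonyl carbon C7 is attacked by the electron-rich, prenyl-bearing alkyne carbon C8 while the ketene α-carbon C4a bonds to the oxygen-bearing carbon C8a; this polar [2+2] closes the pyran ring in the fused mode, as a six-membered ring through C4–C3–C2–O1, and gives 22. The alkynyl ether is consumed at this point, so the flask can then be warmed: 22 opens (4π) to dienylketene 23, in which the ring fusion allows only the geometry with the methoxyvinyl group cis to the ketene, ring A closes by thermal 6π electrocyclisation (C6–C7), and dienone 24 tautomerises to the C7 phenol. The closest known reaction type is the intermolecular Danheiser benzannulation of cyclobutenones with alkoxy- or silyloxyalkynes, including its variant with vinylketenes generated by light at room temperature; tethering the partners through the alkynyl ether oxygen is without precedent. No stereocentre is created that persists: the quaternary C4a of 22 is transient and becomes aromatic, and C2 stays R because no bond to it is made or broken. The step needs regioselectivity in the [2+2], and the polarisation of the alkynyl ether and the length of the tether direct it the same way, since the reverse orientation would require a bridged ring. It needs chemoselectivity for the alkynyl ether over the prenyl alkene, which the far higher reactivity of alkynyl ethers towards ketenes secures. It needs the alkynyl ether to survive until it is captured, which is why the first stage uses light below 20 °C and not the heat that thermal opening of 20 would demand; high dilution suppresses ketene dimerisation.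

Step 14
Reactants: 25 (2R)-5-methoxy-2-[3-methoxy-5-(methoxymethoxy)phenyl]-8-(3-methylbut-2-en-1-yl)-3,4-dihydro-2H-chromen-7-ol
Product: 26 (2R)-2-(3-hydroxy-5-methoxyphenyl)-5-methoxy-8-(3-methylbut-2-en-1-yl)-3,4-dihydro-2H-chromen-7-ol
Conditions: HCl (0.5 M in MeOH), 20 °C
Reagents that add atoms: none
Why: Acid-catalysed acetal exchange with methanol frees the ring B phenol. Dilute acid at room temperature is used so that closure of the prenyl group onto the C7 hydroxyl does not compete, and the C2–O1 bond, which has no para donor on ring B, should not ionise.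

## Compound list

1 | methyl 3-hydroxy-5-methoxybenzoate | COC(=O)c1cc(O)cc(OC)c1 | starting material
2 | methyl 3-methoxy-5-(methoxymethoxy)benzoate | COC(=O)c1cc(OC)cc(OCOC)c1 | intermediate
3 | ethyl acetate | CCOC(C)=O | starting material
4 | ethyl 3-[3-methoxy-5-(methoxymethoxy)phenyl]-3-oxopropanoate | CCOC(=O)CC(=O)c1cc(OC)cc(OCOC)c1 | intermediate
5 | ethyl (3R)-3-hydroxy-3-[3-methoxy-5-(methoxymethoxy)phenyl]propanoate | CCOC(=O)C[C@@H](O)c1cc(OC)cc(OCOC)c1 | intermediate
6 | (1R)-1-[3-methoxy-5-(methoxymethoxy)phenyl]propane-1,3-diol | OCC[C@@H](O)c1cc(OC)cc(OCOC)c1 | intermediate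
7 | (1R)-1-[3-methoxy-5-(methoxymethoxy)phenyl]-3-[(triisopropylsilyl)oxy]propan-1-ol | CC(C)[Si](OCC[C@@H](O)c1cc(OC)cc(OCOC)c1)(C(C)C)C(C)C | intermediate
8 | trichloroethylene | ClC=C(Cl)Cl | starting material
9 | {(3R)-3-[(E)-1,2-dichloroethenyl]oxy-3-[3-methoxy-5-(methoxymethoxy)phenyl]propoxy}triisopropylsilane | CC(C)[Si](OCC[C@@H](O/C(Cl)=C\Cl)c1cc(OC)cc(OCOC)c1)(C(C)C)C(C)C | intermediate
10 | prenyl bromide (1-bromo-3-methylbut-2-ene) | CC(C)=CCBr | starting material
11 | lithium 2-{(1R)-1-[3-methoxy-5-(methoxymethoxy)phenyl]-3-[(triisopropylsilyl)oxy]propoxy}ethynide | CC(C)[Si](OCC[C@@H](OC#C[Li])c1cc(OC)cc(OCOC)c1)(C(C)C)C(C)C | intermediate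
12 | {(3R)-3-[3-methoxy-5-(methoxymethoxy)phenyl]-3-[(5-methylhex-4-en-1-yn-1-yl)oxy]propoxy}triisopropylsilane | CC(C)[Si](OCC[C@@H](OC#CCC=C(C)C)c1cc(OC)cc(OCOC)c1)(C(C)C)C(C)C | intermediate
13 | (3R)-3-[3-methoxy-5-(methoxymethoxy)phenyl]-3-[(5-methylhex-4-en-1-yn-1-yl)oxy]propan-1-ol | OCC[C@@H](OC#CCC=C(C)C)c1cc(OC)cc(OCOC)c1 | intermediate
14 | (3R)-3-[3-methoxy-5-(methoxymethoxy)phenyl]-3-[(5-methylhex-4-en-1-yn-1-yl)oxy]propyl methanesulfonate | CS(=O)(=O)OCC[C@@H](OC#CCC=C(C)C)c1cc(OC)cc(OCOC)c1 | intermediate
15 | 1-{(1R)-3-iodo-1-[(5-methylhex-4-en-1-yn-1-yl)oxy]propyl}-3-methoxy-5-(methoxymethoxy)benzene | ICC[C@@H](OC#CCC=C(C)C)c1cc(OC)cc(OCOC)c1 | intermediate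
16 | cyclobutane-1,3-dione | O=C1CC(=O)C1 | starting material
17 | 3-methoxycyclobut-2-en-1-one | COC1=CC(=O)C1 | intermediate
18 | 2-iodo-3-methoxycyclobut-2-en-1-one | COC1=C(I)C(=O)C1 | intermediate
19 | {(3R)-3-[3-methoxy-5-(methoxymethoxy)phenyl]-3-[(5-methylhex-4-en-1-yn-1-yl)oxy]propyl}zinc iodide | I[Zn]CC[C@@H](OC#CCC=C(C)C)c1cc(OC)cc(OCOC)c1 | intermediate
20 | 3-methoxy-2-{(3R)-3-[3-methoxy-5-(methoxymethoxy)phenyl]-3-[(5-methylhex-4-en-1-yn-1-yl)oxy]propyl}cyclobut-2-en-1-one | COC1=C(CC[C@@H](OC#CCC=C(C)C)c2cc(OC)cc(OCOC)c2)C(=O)C1 | intermediate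
21 | (5R)-2-(1-methoxyethenyl)-5-[3-methoxy-5-(methoxymethoxy)phenyl]-5-[(5-methylhex-4-en-1-yn-1-yl)oxy]pent-1-en-1-one (vinylketene) | C=C(OC)C(=C=O)CC[C@@H](OC#CCC=C(C)C)c1cc(OC)cc(OCOC)c1 | intermediate
22 | (3R)-6-(1-methoxyethenyl)-3-[3-methoxy-5-(methoxymethoxy)phenyl]-8-(3-methylbut-2-en-1-yl)-2-oxabicyclo[4.2.0]oct-1(8)-en-7-one, both epimers at the quaternary ring-fusion carbon | O=C1C(CC=C(C)C)=C2O[C@@H](c3cc(OC)cc(OCOC)c3)CCC12C(=C)OC | intermediate
23 | 2-{(2R)-5-(1-methoxyethenyl)-2-[3-methoxy-5-(methoxymethoxy)phenyl]-3,4-dihydro-2H-pyran-6-yl}-5-methylhexa-1,4-dien-1-one (dienylketene) | O=C=C(CC=C(C)C)C1=C(C(=C)OC)CC[C@H](c2cc(OC)cc(OCOC)c2)O1 | intermediate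
24 | (2R)-5-methoxy-2-[3-methoxy-5-(methoxymethoxy)phenyl]-8-(3-methylbut-2-en-1-yl)-2,3,4,6-tetrahydro-7H-chromen-7-one | O=C1CC(OC)=C2CC[C@H](c3cc(OC)cc(OCOC)c3)OC2=C1CC=C(C)C | intermediate
25 | (2R)-5-methoxy-2-[3-methoxy-5-(methoxymethoxy)phenyl]-8-(3-methylbut-2-en-1-yl)-3,4-dihydro-2H-chromen-7-ol | COCOc1cc(OC)cc([C@H]2CCc3c(OC)cc(O)c(CC=C(C)C)c3O2)c1 | intermediate
26 | (2R)-2-(3-hydroxy-5-methoxyphenyl)-5-methoxy-8-(3-methylbut-2-en-1-yl)-3,4-dihydro-2H-chromen-7-ol | COc1cc(O)cc([C@H]2CCc3c(OC)cc(O)c(CC=C(C)C)c3O2)c1 | target

## Step count and least certain steps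

Total step count: 14. Longest linear sequence: 12 (steps 1 to 9, 12, 13 and 14). Steps 10 and 11 make the four-carbon partner.

Step 13 (key step, new method). The most likely failure is that vinylketene 21 recloses or dimerises faster than it is captured, because the [2+2] must pass through a fused six-membered arrangement that contains the linear O–C≡C unit. The second risk is that the light-driven opening is inefficient and the alkynyl ether decays by retro-ene elimination or sigmatropic shift before capture. The fallback uses known chemistry: an intermolecular benzannulation followed by a Mitsunobu ring closure. It sets out from 4 and returns at 25.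
- Transfer hydrogenation of 4 with RuCl(p-cymene)[(S,S)-TsDPEN] gives the (S)-hydroxy ester F1, and LiAlH4 gives the (S)-diol F2.
- Selective iodination of the primary hydroxyl (I2, PPh3, imidazole) gives iodo alcohol F3, and TBSCl with imidazole gives silyl ether F4.
- Zinc insertion and Negishi coupling with 18, as in step 12, give cyclobutenone F5, which carries no alkynyl ether and can be heated.
- Heating F5 in toluene at 80 to 110 °C with silyloxyalkyne F6 gives phenol F7 with the same ring A pattern. F6 is made by Kowalski homologation of ethyl 4-methylpent-3-enoate (LiCHBr2, then n-BuLi) and O-silylation of the lithium ynolate with TIPSCl.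
- Bu4NF removes both silyl groups to give triol F8. PPh3 and DIAD then close the pyran ring by attack of the C8a phenol on C2 with inversion, which turns the (S)-carbinol into the (R)-flavan 25.

Step 12. Zinc insertion may be too slow at or below 25 °C, so that the alkynyl ether decays or the organozinc is protonated before coupling, and the strained iodoenone may not survive oxidative addition cleanly. The fallback replaces the organozinc by a borate and sets out from 15 and returns at 20. Iodine–lithium exchange of 15 with t-BuLi at −78 °C in the presence of 9-methoxy-9-borabicyclo[3.3.1]nonane gives the lithium alkylborate F9 within minutes. F9 is then coupled with 18 by B-alkyl Suzuki–Miyaura reaction (PdCl2(dppf), aq. K3PO4, DMF, 20 °C).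

Step 7. C-alkylation of the weakly nucleophilic lithium alkynyl ether may be incomplete, attack may occur at the tertiary end of the allyl system, or the alkynyl ether may be lost on warming. The fallback separates alkyne formation from prenylation and sets out from 9 and returns at 12. Treatment of 9 with n-BuLi and a cold methanol quench gives the terminal alkynyl ether F10. F10 is then allylated with 10 through its copper acetylide (CuI, K2CO3, NaI, DMF, 20 °C), a coupling that favours the unbranched 1,4-enyne.

Step 6. Under KH the silyl group may move from the primary to the benzylic oxygen, so that the wrong alkoxide is vinylated, or the benzylic alkoxide may fragment. The fallback avoids a free alkoxide and sets out from 7 and returns at 11. Formylation of 7 (formic acid, DCC, DMAP) gives the formate F11. Dibromomethylenation with CBr4 and PPh3 gives the dibromovinyl ether F12. Treatment of F12 with n-BuLi (2 equiv, −78 °C) causes bromine–lithium exchange and rearrangement to lithium alkynyl ether 11, which is prenylated as in step 7.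

## Further compounds

F1 | step 13 | ethyl (3S)-3-hydroxy-3-[3-methoxy-5-(methoxymethoxy)phenyl]propanoate | CCOC(=O)C[C@H](O)c1cc(OC)cc(OCOC)c1
F2 | step 13 | (1S)-1-[3-methoxy-5-(methoxymethoxy)phenyl]propane-1,3-diol | OCC[C@H](O)c1cc(OC)cc(OCOC)c1
F3 | step 13 | (1S)-3-iodo-1-[3-methoxy-5-(methoxymethoxy)phenyl]propan-1-ol | ICC[C@H](O)c1cc(OC)cc(OCOC)c1
F4 | step 13 | tert-butyl{(1S)-3-iodo-1-[3-methoxy-5-(methoxymethoxy)phenyl]propoxy}dimethylsilane | ICC[C@H](O[Si](C)(C)C(C)(C)C)c1cc(OC)cc(OCOC)c1
F5 | step 13 | 2-{(3S)-3-[(tert-butyldimethylsilyl)oxy]-3-[3-methoxy-5-(methoxymethoxy)phenyl]propyl}-3-methoxycyclobut-2-en-1-one | COC1=C(CC[C@H](O[Si](C)(C)C(C)(C)C)c2cc(OC)cc(OCOC)c2)C(=O)C1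
F6 | step 13 | triisopropyl[(5-methylhex-4-en-1-yn-1-yl)oxy]silane | CC(C)=CCC#CO[Si](C(C)C)(C(C)C)C(C)C
F7 | step 13 | 4-{(3S)-3-[(tert-butyldimethylsilyl)oxy]-3-[3-methoxy-5-(methoxymethoxy)phenyl]propyl}-5-methoxy-2-(3-methylbut-2-en-1-yl)-3-[(triisopropylsilyl)oxy]phenol | COc1cc(O)c(CC=C(C)C)c(O[Si](C(C)C)(C(C)C)C(C)C)c1CC[C@H](O[Si](C)(C)C(C)(C)C)c1cc(OC)cc(OCOC)c1
F8 | step 13 | 4-{(3S)-3-hydroxy-3-[3-methoxy-5-(methoxymethoxy)phenyl]propyl}-5-methoxy-2-(3-methylbut-2-en-1-yl)benzene-1,3-diol | COc1cc(O)c(CC=C(C)C)c(O)c1CC[C@H](O)c1cc(OC)cc(OCOC)c1
F9 | step 12 | lithium 9-methoxy-9-{(3R)-3-[3-methoxy-5-(methoxymethoxy)phenyl]-3-[(5-methylhex-4-en-1-yn-1-yl)oxy]propyl}-9-boranuidabicyclo[3.3.1]nonane | [Li+].CO[B-]1(CC[C@@H](OC#CCC=C(C)C)c2cc(OC)cc(OCOC)c2)C2CCCC1CCC2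
F10 | step 7 | {(3R)-3-(ethynyloxy)-3-[3-methoxy-5-(methoxymethoxy)phenyl]propoxy}triisopropylsilane | CC(C)[Si](OCC[C@@H](OC#C)c1cc(OC)cc(OCOC)c1)(C(C)C)C(C)C
F11 | step 6 | (1R)-1-[3-methoxy-5-(methoxymethoxy)phenyl]-3-[(triisopropylsilyl)oxy]propyl formate | CC(C)[Si](OCC[C@@H](OC=O)c1cc(OC)cc(OCOC)c1)(C(C)C)C(C)C
F12 | step 6 | {(3R)-3-[(2,2-dibromoethenyl)oxy]-3-[3-methoxy-5-(methoxymethoxy)phenyl]propoxy}triisopropylsilane | CC(C)[Si](OCC[C@@H](OC=C(Br)Br)c1cc(OC)cc(OCOC)c1)(C(C)C)C(C)C
A1 | alternative 1 | 3-[(tert-butyldimethylsilyl)oxy]-5-methoxybenzaldehyde | COc1cc(C=O)cc(O[Si](C)(C)C(C)(C)C)c1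
A2 | alternative 1 | (E)-1-methoxy-3-[(trimethylsilyl)oxy]buta-1,3-diene | CO/C=C/C(=C)O[Si](C)(C)C
A3 | alternative 1 | (2R)-2-{3-[(tert-butyldimethylsilyl)oxy]-5-methoxyphenyl}-2,3-dihydro-4H-pyran-4-one | COc1cc(O[Si](C)(C)C(C)(C)C)cc([C@H]2CC(=O)C=CO2)c1
A4 | alternative 2 | 1-iodo-5-methoxy-2-(3-methylbut-2-en-1-yl)-3-[(triisopropylsilyl)oxy]benzene | COc1cc(I)c(CC=C(C)C)c(O[Si](C(C)C)(C(C)C)C(C)C)c1
A5 | alternative 2 | (2R)-2-{3-methoxy-5-[(triisopropylsilyl)oxy]phenyl}oxetane | COc1cc(O[Si](C(C)C)(C(C)C)C(C)C)cc([C@H]2CCO2)c1
A6 | alternative 2 | (2R)-5-methoxy-2-{3-methoxy-5-[(triisopropylsilyl)oxy]phenyl}-8-(3-methylbut-2-en-1-yl)-7-[(triisopropylsilyl)oxy]-3,4-dihydro-2H-chromene | COc1cc(O[Si](C(C)C)(C(C)C)C(C)C)cc([C@H]2CCc3c(OC)cc(O[Si](C(C)C)(C(C)C)C(C)C)c(CC=C(C)C)c3O2)c1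
A7 | alternative 3 | 4-[(tert-butyldimethylsilyl)oxy]-2-hydroxy-6-methoxy-3-(3-methylbut-2-en-1-yl)benzaldehyde | COc1cc(O[Si](C)(C)C(C)(C)C)c(CC=C(C)C)c(O)c1C=O
A8 | alternative 3 | (E)-3-{3-[(tert-butyldimethylsilyl)oxy]-5-methoxyphenyl}prop-2-enal | COc1cc(/C=C/C=O)cc(O[Si](C)(C)C(C)(C)C)c1
A9 | alternative 3 | (2S)-7-[(tert-butyldimethylsilyl)oxy]-2-{3-[(tert-butyldimethylsilyl)oxy]-5-methoxyphenyl}-5-methoxy-8-(3-methylbut-2-en-1-yl)-2H-chromene-3-carbaldehyde | COc1cc(O[Si](C)(C)C(C)(C)C)cc([C@H]2C(C=O)=Cc3c(OC)cc(O[Si](C)(C)C(C)(C)C)c(CC=C(C)C)c3O2)c1
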